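## Retrosynthetic overview

- The target is two 7-hydroxychroman-3-ols joined through one catechol ring (the central ring). The "upper" chroman carries it at C4 (2R,3S,4R, all-trans); the "lower" chroman carries it at C2 (2S,3S, cis). The last disconnection removes six O-benzyl groups.
- Both C3 centres and upper C4 are relayed from the two C2 aryl-ether centres: LiBH(s-Bu)3 on a lower chroman-3-one gives cis, and hydroboration of an upper 4-aryl-2H-chromene anti to the C2 aryl group gives trans,trans.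
- Key disconnection: both pyran rings are cut at C4–C4a, back to one bis(aryl propargyl ether). Forward, one gold-catalysed operation closes the lower pyran ring first (alkyne oxidation, carbene arylation to the chroman-3-one) and the upper pyran ring second (6-endo-dig hydroarylation to the 2H-chromene).
- The two C2–O bonds are cut to 3-(benzyloxy)phenol and racemic propargylic acetates (copper-catalysed enantioconvergent etherification, mirror-image ligands for the two centres). The aryl–alkyne bond is a Sonogashira disconnection.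
- Everything traces to 3,4-bis(benzyloxy)benzaldehyde (used twice, once as its 6-bromo derivative), ethynylmagnesium bromide and 3-(benzyloxy)phenol. All six benzene rings are bought.

Assumption: the facial sense quoted for each chiral ligand is taken by analogy with simple 1-arylpropargyl esters; if it proves opposite, the enantiomeric ligand is used with no other change.

## Route

Step 1
Reactants: 1 3,4-bis(benzyloxy)benzaldehyde
Product: 2 4,5-bis(benzyloxy)-2-bromobenzaldehyde
Conditions: Br2 (1.05 equiv), AcOH, rt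
Reagents that add atoms: bromine, BrBr
Why: Electrophilic aromatic bromination goes to the only ring position para to an ether oxygen (C6, next to the formyl group), as with veratraldehyde; no stereocentre is involved.

Step 2
Reactants: 1 3,4-bis(benzyloxy)benzaldehyde; 3 ethynylmagnesium bromide
Product: 5 (±)-1-[3,4-bis(benzyloxy)phenyl]prop-2-yn-1-yl acetate, via bromomagnesium propargylic alkoxide 4 (not isolated)
Conditions: HC≡CMgBr (1.2 equiv), THF, 0 °C; then Ac2O (1.5 equiv), DMAP (cat.), 0 °C → rt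
Reagents that add atoms: acetic anhydride, CC(=O)OC(C)=O
Why: Grignard 1,2-addition to the aldehyde followed by in situ O-acylation of the magnesium alkoxide; the carbinol centre is left racemic because step 3 converges both enantiomers.

Step 3
Reactants: 5 (±)-1-[3,4-bis(benzyloxy)phenyl]prop-2-yn-1-yl acetate; 6 3-(benzyloxy)phenol
Product: 7 1-(benzyloxy)-3-{[(1S)-1-[3,4-bis(benzyloxy)phenyl]prop-2-yn-1-yl]oxy}benzene
Conditions: CuOTf·½C6H6 (5 mol %), (R,R)-Ph-pybox [2,6-bis((4R)-4-phenyl-4,5-dihydrooxazol-2-yl)pyridine] (10 mol %), i-Pr2NEt (1.2 equiv), THF, −10 °C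
Reagents that add atoms: none
Why: Copper-catalysed enantioselective propargylic substitution (Nishibayashi-type etherification): the copper acetylide of 5 loses acetate to a planar copper allenylidene, so both enantiomers converge, and the pybox-bound copper lets the phenol oxygen attack one face to set the (S) ether centre that becomes upper C2.

Step 4
Reactants: 2 4,5-bis(benzyloxy)-2-bromobenzaldehyde; 7 1-(benzyloxy)-3-{[(1S)-1-[3,4-bis(benzyloxy)phenyl]prop-2-yn-1-yl]oxy}benzene
Product: 8 4,5-bis(benzyloxy)-2-{(3R)-3-[3-(benzyloxy)phenoxy]-3-[3,4-bis(benzyloxy)phenyl]prop-1-yn-1-yl}benzaldehyde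
Conditions: PdCl2(MeCN)2 (2 mol %), XPhos (6 mol %), Cs2CO3 (2 equiv), MeCN, 70 °C
Reagents that add atoms: none
Why: Copper-free Sonogashira coupling at the C–Br bond activated by the ortho formyl group; without copper the propargylic ether cannot ionise through an acetylide, so the centre is untouched (its label changes from S to R only because the alkyne now outranks the aryl group).

Step 5
Reactants: 8 4,5-bis(benzyloxy)-2-{(3R)-3-[3-(benzyloxy)phenoxy]-3-[3,4-bis(benzyloxy)phenyl]prop-1-yn-1-yl}benzaldehyde; 3 ethynylmagnesium bromide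
Product: 10 1-[4,5-bis(benzyloxy)-2-{(3R)-3-[3-(benzyloxy)phenoxy]-3-[3,4-bis(benzyloxy)phenyl]prop-1-yn-1-yl}phenyl]prop-2-yn-1-yl acetate (about 1:1 epimers at the acetoxy carbon), via bromomagnesium alkoxide 9 (not isolated)
Conditions: HC≡CMgBr (1.2 equiv), THF, −20 °C; then Ac2O (1.5 equiv), DMAP (cat.), 0 °C → rt
Reagents that add atoms: acetic anhydride, CC(=O)OC(C)=O
Why: Same Grignard addition and in situ acylation as in step 2; the new centre forms as both epimers, which step 6 converges.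

Step 6
Reactants: 10 the propargylic acetate of step 5 (epimer mixture); 6 3-(benzyloxy)phenol
Product: 11 1-(benzyloxy)-3-{[(1R)-1-[4,5-bis(benzyloxy)-2-{(3R)-3-[3-(benzyloxy)phenoxy]-3-[3,4-bis(benzyloxy)phenyl]prop-1-yn-1-yl}phenyl]prop-2-yn-1-yl]oxy}benzene
Conditions: CuOTf·½C6H6 (5 mol %), (S,S)-Ph-pybox (10 mol %), i-Pr2NEt (1.2 equiv), THF, −10 °C
Reagents that add atoms: none
Why: Second copper-catalysed enantioconvergent propargylic etherification, now with the mirror-image ligand, sets under catalyst control the (R) ether centre that becomes lower C2; the internal alkyne and the existing ether cannot form an acetylide and are not touched.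

Step 7
Reactants: 11 the bis(aryl propargyl ether) of step 6
Product: 13 (2S)-7-(benzyloxy)-2-{4,5-bis(benzyloxy)-2-[(2S)-7-(benzyloxy)-2-[3,4-bis(benzyloxy)phenyl]-2H-chromen-4-yl]phenyl}chroman-3-one, via mono-cyclised chroman-3-one 12 (not isolated)
Conditions: [(Me4tBuXPhos)Au]NTf2 (5 mol %; Me4tBuXPhos = 2-di-tert-butylphosphino-3,4,5,6-tetramethyl-2′,4′,6′-triisopropylbiphenyl), 2,6-dichloropyridine N-oxide (1.15 equiv), ClCH2CH2Cl, rt then 50 °C, under N2; short silica plug, used at once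
Reagents that add atoms: 2,6-dichloropyridine N-oxide, [O-][n+]1c(Cl)cccc1Cl
Why: Proposed new method: the two gold-catalysed ring closures are each known but have not been run together on one substrate; monovalent gold with the bulky biaryl phosphine activates the terminal alkyne fastest, the N-oxide adds at its internal carbon and loses 2,6-dichloropyridine to give an α-oxo gold carbene that is captured by the aryloxy ring para to OBn (closest known type: gold-catalysed oxidation of aryl propargyl ethers to chroman-3-ones), and the same catalyst then promotes 6-endo-dig hydroarylation of the aryl-substituted alkyne by the second aryloxy ring (closest known type: gold-catalysed cyclisation of aryl propargyl ethers to 2H-chromenes); no bond to either C2 centre is made or broken, so both configurations from steps 3 and 6 are kept.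

Step 8
Reactants: 13 the keto-chromene of step 7
Product: 16 (2S,3S)-7-(benzyloxy)-2-{4,5-bis(benzyloxy)-2-[(2R,3S,4R)-7-(benzyloxy)-2-[3,4-bis(benzyloxy)phenyl]-3-hydroxychroman-4-yl]phenyl}chroman-3-ol, via lithium cis-chroman-3-olate 14 (not isolated), via upper C3 alkylborane 15 (not isolated)
Conditions: LiBH(s-Bu)3 (1.5 equiv), THF, −78 °C; then BH3·THF (6 equiv), −78 °C → rt; then NaOH, H2O2, H2O, 0 °C → rt
Reagents that add atoms: hydrogen peroxide, OO
Why: LiBH(s-Bu)3 attacks the chroman-3-one from the face away from the C2 aryl group to give the 2,3-cis alkoxide (known for benzylated flavan-3-ones), then syn hydroboration of the 4-aryl-2H-chromene puts boron at C3 and hydrogen at C4 on the face anti to the C2 aryl group, and oxidation with retention gives the upper 2,3-trans-3,4-trans arrangement.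

Step 9
Reactants: 16 the hexabenzyl ether of step 8
Product: 17 (2S,3S)-2-{2-[(2R,3S,4R)-2-(3,4-dihydroxyphenyl)-3,7-dihydroxychroman-4-yl]-4,5-dihydroxyphenyl}chroman-3,7-diol (CNP0244903.4)
Conditions: H2 (1 atm), Pd(OH)2/C, THF/MeOH, rt
Reagents that add atoms: none
Why: Hydrogenolysis of the six benzyl ethers over Pd(OH)2/C under neutral conditions leaves the chroman C2–O1 bonds, the diarylmethine C4 and all five stereocentres untouched, as is routine for benzylated flavan-3-ol oligomers.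

## Compound list

1 | 3,4-bis(benzyloxy)benzaldehyde | O=Cc1ccc(OCc2ccccc2)c(OCc2ccccc2)c1 | starting material
2 | 4,5-bis(benzyloxy)-2-bromobenzaldehyde | O=Cc1cc(OCc2ccccc2)c(OCc2ccccc2)cc1Br | intermediate
3 | ethynylmagnesium bromide | C#C[Mg]Br | starting material
4 | bromomagnesium 1-[3,4-bis(benzyloxy)phenyl]prop-2-yn-1-olate (racemic) | C#CC(O[Mg]Br)c1ccc(OCc2ccccc2)c(OCc2ccccc2)c1 | intermediate
5 | (±)-1-[3,4-bis(benzyloxy)phenyl]prop-2-yn-1-yl acetate | CC(=O)OC(C#C)c1ccc(OCc2ccccc2)c(OCc2ccccc2)c1 | intermediate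
6 | 3-(benzyloxy)phenol | Oc1cccc(OCc2ccccc2)c1 | starting material
7 | 1-(benzyloxy)-3-{[(1S)-1-[3,4-bis(benzyloxy)phenyl]prop-2-yn-1-yl]oxy}benzene | C#C[C@@H](c1ccc(OCc2ccccc2)c(OCc2ccccc2)c1)Oc1cccc(OCc2ccccc2)c1 | intermediate
8 | 4,5-bis(benzyloxy)-2-{(3R)-3-[3-(benzyloxy)phenoxy]-3-[3,4-bis(benzyloxy)phenyl]prop-1-yn-1-yl}benzaldehyde | O=Cc1cc(OCc2ccccc2)c(OCc2ccccc2)cc1C#C[C@@H](c1ccc(OCc2ccccc2)c(OCc2ccccc2)c1)Oc1cccc(OCc2ccccc2)c1 | intermediate
9 | bromomagnesium 1-[4,5-bis(benzyloxy)-2-{(3R)-3-[3-(benzyloxy)phenoxy]-3-[3,4-bis(benzyloxy)phenyl]prop-1-yn-1-yl}phenyl]prop-2-yn-1-olate (both epimers at C1) | C#CC(O[Mg]Br)c1cc(OCc2ccccc2)c(OCc2ccccc2)cc1C#C[C@@H](c1ccc(OCc2ccccc2)c(OCc2ccccc2)c1)Oc1cccc(OCc2ccccc2)c1 | intermediate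
10 | 1-[4,5-bis(benzyloxy)-2-{(3R)-3-[3-(benzyloxy)phenoxy]-3-[3,4-bis(benzyloxy)phenyl]prop-1-yn-1-yl}phenyl]prop-2-yn-1-yl acetate (both epimers at C1) | C#CC(OC(C)=O)c1cc(OCc2ccccc2)c(OCc2ccccc2)cc1C#C[C@@H](c1ccc(OCc2ccccc2)c(OCc2ccccc2)c1)Oc1cccc(OCc2ccccc2)c1 | intermediate
11 | 1-(benzyloxy)-3-{[(1R)-1-[4,5-bis(benzyloxy)-2-{(3R)-3-[3-(benzyloxy)phenoxy]-3-[3,4-bis(benzyloxy)phenyl]prop-1-yn-1-yl}phenyl]prop-2-yn-1-yl]oxy}benzene | C#C[C@@H](Oc1cccc(OCc2ccccc2)c1)c1cc(OCc2ccccc2)c(OCc2ccccc2)cc1C#C[C@@H](c1ccc(OCc2ccccc2)c(OCc2ccccc2)c1)Oc1cccc(OCc2ccccc2)c1 | intermediate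
12 | (2S)-7-(benzyloxy)-2-[4,5-bis(benzyloxy)-2-{(3R)-3-[3-(benzyloxy)phenoxy]-3-[3,4-bis(benzyloxy)phenyl]prop-1-yn-1-yl}phenyl]chroman-3-one | c1ccccc1COc1ccc2c(c1)O[C@@H](c1cc(OCc3ccccc3)c(OCc3ccccc3)cc1C#C[C@@H](c1ccc(OCc3ccccc3)c(OCc3ccccc3)c1)Oc1cccc(OCc3ccccc3)c1)C(=O)C2 | intermediate
13 | (2S)-7-(benzyloxy)-2-{4,5-bis(benzyloxy)-2-[(2S)-7-(benzyloxy)-2-[3,4-bis(benzyloxy)phenyl]-2H-chromen-4-yl]phenyl}chroman-3-one | c1ccccc1COc1ccc2c(c1)O[C@@H](c1cc(OCc3ccccc3)c(OCc3ccccc3)cc1C=4c3ccc(OCc5ccccc5)cc3O[C@H](c3ccc(OCc5ccccc5)c(OCc5ccccc5)c3)C4)C(=O)C2 | intermediate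
14 | lithium (2S,3S)-7-(benzyloxy)-2-{4,5-bis(benzyloxy)-2-[(2S)-7-(benzyloxy)-2-[3,4-bis(benzyloxy)phenyl]-2H-chromen-4-yl]phenyl}chroman-3-olate (2,3-cis) | c1ccccc1COc1ccc2c(c1)O[C@@H](c1cc(OCc3ccccc3)c(OCc3ccccc3)cc1C=4c3ccc(OCc5ccccc5)cc3O[C@H](c3ccc(OCc5ccccc5)c(OCc5ccccc5)c3)C4)[C@@H](O[Li])C2 | intermediate
15 | upper C3 alkylborane of 14, drawn as the monoalkylborane: BH2 on upper C3, trans to both flanking aryl groups (same arrangement as the upper OH of 16); lower ring as in 14 | c1ccccc1COc1ccc2c(c1)O[C@@H](c1cc(OCc3ccccc3)c(OCc3ccccc3)cc1[C@@H]1c3ccc(OCc4ccccc4)cc3O[C@H](c3ccc(OCc4ccccc4)c(OCc4ccccc4)c3)[C@H]1B)[C@@H](O[Li])C2 | intermediate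
16 | (2S,3S)-7-(benzyloxy)-2-{4,5-bis(benzyloxy)-2-[(2R,3S,4R)-7-(benzyloxy)-2-[3,4-bis(benzyloxy)phenyl]-3-hydroxychroman-4-yl]phenyl}chroman-3-ol | c1ccccc1COc1ccc2c(c1)O[C@@H](c1cc(OCc3ccccc3)c(OCc3ccccc3)cc1[C@@H]1c3ccc(OCc4ccccc4)cc3O[C@H](c3ccc(OCc4ccccc4)c(OCc4ccccc4)c3)[C@H]1O)[C@@H](O)C2 | intermediate
17 | (2S,3S)-2-{2-[(2R,3S,4R)-2-(3,4-dihydroxyphenyl)-3,7-dihydroxychroman-4-yl]-4,5-dihydroxyphenyl}chroman-3,7-diol | Oc1ccc2c(c1)O[C@@H](c1cc(O)c(O)cc1[C@@H]1c3ccc(O)cc3O[C@H](c3ccc(O)c(O)c3)[C@H]1O)[C@@H](O)C2 | target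

## Step count and risks

Total: 9 steps. Longest linear sequence: 8 steps (steps 2 to 9, from 1).

**Step 7 (gold double cyclisation).** This is the most likely step to fail.
- The α-oxo gold carbene could be trapped by the ortho alkyne or by the central ring instead of the aryloxy ring.
- The ortho aryl-ether oxygen could add to the activated alkyne.
- Closure ortho instead of para to OBn would give 5-benzyloxy isomers.
- The benzylic C2 centres could ionise.

Fallback, setting out from 11 and returning at 13: keep the double ring closure but make the lower ring without the carbene. Treat 11 with PtCl4 (5 mol %) in dioxane with no oxidant, so that both propargyl ethers undergo 6-endo-dig hydroarylation to (2R)-7-(benzyloxy)-2-{4,5-bis(benzyloxy)-2-[(2S)-7-(benzyloxy)-2-[3,4-bis(benzyloxy)phenyl]-2H-chromen-4-yl]phenyl}-2H-chromene F1. Hydroborate only the disubstituted lower C3=C4 bond with 9-BBN and oxidise (NaOH, H2O2) to the lower 2,3-trans alcohol F2. Dess–Martin periodinane then gives ketone 13.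

**Step 6 (second copper-catalysed etherification).**
- The ortho alkynyl group sits next to the allenylidene carbon and may erode the selectivity.
- The resorcinol-type phenol 6 may react through carbon.

Fallback, setting out from 8 and returning at 11: make the centre by C–C bond formation and invert it. Add trimethylsilylacetylene to 8 with Me2Zn and ProPhenol (Trost-type asymmetric alkynylation) to give the (1R)-silylated propargylic alcohol F3. Mitsunobu etherification with 6 (PPh3, DIAD, toluene, −20 °C, inversion) gives the silylated bis(propargyl ether) F4. K2CO3 in MeOH removes silicon to give 11.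

**Step 8 (reduction and hydroboration in one flask).**
- Ketone 13 can epimerise at C2 or air-oxidise before the hydride arrives.
- Cis selectivity rests on that C2 centre.
- The hindered upper alkene may hydroborate slowly.

Fallback, setting out from 13 and returning at 16: turn the C2 lability into the control element. Hydrogenate the ketone with RuCl2(xylbinap)(daipen), t-BuOK, i-PrOH and H2 (Noyori-type hydrogenation with dynamic kinetic resolution; carbonyl-selective, so the alkene and benzyl ethers survive). The catalyst then fixes both lower centres as the free cis-alcohol F5, which is isolated and checked. Hydroboration–oxidation on its own (BH3·THF; then NaOH, H2O2) gives 16.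

## Further compounds

F1 | step 7 | (2R)-7-(benzyloxy)-2-{4,5-bis(benzyloxy)-2-[(2S)-7-(benzyloxy)-2-[3,4-bis(benzyloxy)phenyl]-2H-chromen-4-yl]phenyl}-2H-chromene | c1ccccc1COc1ccc2c(c1)O[C@@H](c1cc(OCc3ccccc3)c(OCc3ccccc3)cc1C=4c3ccc(OCc5ccccc5)cc3O[C@H](c3ccc(OCc5ccccc5)c(OCc5ccccc5)c3)C4)C=C2
F2 | step 7 | (2S,3R)-7-(benzyloxy)-2-{4,5-bis(benzyloxy)-2-[(2S)-7-(benzyloxy)-2-[3,4-bis(benzyloxy)phenyl]-2H-chromen-4-yl]phenyl}chroman-3-ol (2,3-trans) | c1ccccc1COc1ccc2c(c1)O[C@@H](c1cc(OCc3ccccc3)c(OCc3ccccc3)cc1C=4c3ccc(OCc5ccccc5)cc3O[C@H](c3ccc(OCc5ccccc5)c(OCc5ccccc5)c3)C4)[C@H](O)C2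
F3 | step 6 | (1R)-1-[4,5-bis(benzyloxy)-2-{(3R)-3-[3-(benzyloxy)phenoxy]-3-[3,4-bis(benzyloxy)phenyl]prop-1-yn-1-yl}phenyl]-3-(trimethylsilyl)prop-2-yn-1-ol | C[Si](C)(C)C#C[C@H](O)c1cc(OCc2ccccc2)c(OCc2ccccc2)cc1C#C[C@@H](c1ccc(OCc2ccccc2)c(OCc2ccccc2)c1)Oc1cccc(OCc2ccccc2)c1
F4 | step 6 | 1-(benzyloxy)-3-{[(1S)-1-[4,5-bis(benzyloxy)-2-{(3R)-3-[3-(benzyloxy)phenoxy]-3-[3,4-bis(benzyloxy)phenyl]prop-1-yn-1-yl}phenyl]-3-(trimethylsilyl)prop-2-yn-1-yl]oxy}benzene | C[Si](C)(C)C#C[C@@H](Oc1cccc(OCc2ccccc2)c1)c1cc(OCc2ccccc2)c(OCc2ccccc2)cc1C#C[C@@H](c1ccc(OCc2ccccc2)c(OCc2ccccc2)c1)Oc1cccc(OCc2ccccc2)c1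
F5 | step 8 | (2S,3S)-7-(benzyloxy)-2-{4,5-bis(benzyloxy)-2-[(2S)-7-(benzyloxy)-2-[3,4-bis(benzyloxy)phenyl]-2H-chromen-4-yl]phenyl}chroman-3-ol (2,3-cis, free alcohol) | c1ccccc1COc1ccc2c(c1)O[C@@H](c1cc(OCc3ccccc3)c(OCc3ccccc3)cc1C=4c3ccc(OCc5ccccc5)cc3O[C@H](c3ccc(OCc5ccccc5)c(OCc5ccccc5)c3)C4)[C@@H](O)C2
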